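All runs are calculated from invented constants.

The vessel is closed, stirred and isothermal, and each flask gets the same coupling partner charge with a different substrate charge. We carry one quantity, the partner ceiling β: coupling partner charged over substrate charged, in percent of the substrate. Each step that uses coupling partner takes one of it, so target, side product and intermediate C together stay at or below β. For spring, β is 4.33%, and for summer 13.0%.

| flask | substrate | coupling partner | remark | time |
|---|---|---|---|---|
| Saturday's | 0.012 M | 0.065 M | run made earlier |  |
| Thursday's | 0.14 M | 0.065 M | run made earlier |  |
| Monday's | 1.2 M | 0.065 M | run made earlier |  |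
| midnight | 0.015 M | 0.0650 M |  | 30 h |
| noon | 0.050 M | 0.0650 M |  | 30 h |
| dawn | 0.15 M | 0.0650 M |  | 30 h |
| summer | 0.50 M | 0.0650 M |  | 30 h |
| spring | 1.5 M | 0.0650 M |  | 30 h |

| Saturday's: time / h | Saturday's: target / % | Thursday's: time / h | Thursday's: target / % | Monday's: time / h | Monday's: target / % |
|---|---|---|---|---|---|
| 4.00 | 13 | 2.00 | 5 | 4.00 | 1 |
| 8.00 | 21 | 5.00 | 6 | 8.00 | 0 |
| 12.0 | 27 | 10.0 | 12 | 12.0 | 0 |
| 15.0 | 34 | 15.0 | 13 | 15.0 | 1 |

(each reading ± 1.5 percentage points)

* [target] at the end for midnight, noon, dawn, summer, spring, in this order
* how that number moves from the first to the last of them (falls all the way / rises, then falls / falls, then rises / rises all the way / hardly changes)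

- steps under discussion: coupling partner + intermediate B <-> intermediate C; substrate -> intermediate A; intermediate A -> intermediate B; substrate + coupling partner -> side product; coupling partner + intermediate A -> target
- "hardly changes" means that all values lie within two and a half points (for a concentration: within two and a half percent of the largest)

We watch Thursday's run in slow motion, with β at 46.4%. In the first hours target reads 5% at 2.00 h, while Saturday's reads 13% at 4.00 h. In the middle the two part. Saturday's gains 21 percentage points by 15.0 h, and Thursday's gains 8 points over a longer stretch. At the end Thursday's target reads 13%, or 0.0182 M, which is 28.0% of the partner charged. That draw sits badly with so slow a pace, so we suspect that partner went early to the other steps. Monday's readings stay at 1% or below, inside the scatter of 1.5 points, under a β of 5.42%.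

Our own reckoning follows. In midnight, β is 433%, so substrate is the limiting reagent, and full conversion would take a quarter of the partner. We can freeze partner there and treat the target step as pseudo-first-order. From dawn on, substrate exceeds partner, and we expect target's part of the ceiling to shrink. We commit to a row that rises to dawn and then falls, with summer and spring near or below 0.0120 M, an estimate from Monday's last reading that carries its scatter.

The forecast gave 0.0075 M, 0.016 M, 0.021 M, 0.018 M and 0.014 M, shape "rises, then falls", on the ground that “Target is therefore capped at about a quarter to a third of the partner”. Its summer and spring values lie above our estimate.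

The flasks give 0.00682 M, 0.0190 M, 0.0241 M, 0.00373 M and 4.11 × 10⁻⁴ M, shape "rises, then falls".

    coupling partner + intermediate B ⇌ intermediate C (K = 11.0 L mol⁻¹, k = 0.0100 L mol⁻¹ min⁻¹)
    substrate → intermediate A (k = 0.0360 min⁻¹)
    intermediate A → intermediate B (k = 2.30 × 10⁻⁴ min⁻¹)
    substrate + coupling partner → side product (k = 0.270 L mol⁻¹ min⁻¹)
    coupling partner + intermediate A → target (k = 0.0150 L mol⁻¹ min⁻¹)

The forecast parts from the flask at summer and spring. In spring, at 30.0 h, side product stands at 4.31% against a β of 4.33%, coupling partner at 0% of its charge, and target at 0.0274%. The consumption of coupling partner is the largest single effect: with partner held at its charge, spring gives 0.721 M of target instead of 4.11 × 10⁻⁴ M. Summer, with a β of 13.0%, ends with side product at 12.2% and target at 0.747%.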